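**Retrosynthetic overview**
1. Target 24 ← global desilylation of the tris-silylated flavanone 23.
2. 23 ← one-flask double annulation of the acyclic δ-hydroxy-β-diketo-dioxinone 20. Ring C closes first by cyclodehydration to a 2-aryl-2,3-dihydro-4H-pyran-4-one (C2 carried in unchanged). Ring A then closes by dioxinone → acylketene → 6π closure onto the pyranone C=C and aromatisation. Ring B is bought.
3. 20 ← dianion of keto-dioxinone 17 + (S)-β-hydroxy Weinreb amide 6 (C2 set by asymmetric transfer hydrogenation).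
4. 17 ← 5-iodo-dioxinone 12 + allylic acetate 10 (alkenyl–allyl Negishi coupling puts the side chain on the carbon that becomes C6), then C-acetylation.
5. 10 ← geranyl acetate by Shi epoxidation (sets C6″), epoxide → allylic alcohol isomerisation and silylation.

Assumption: the target is the (2S,6″R) isomer as read from the SMILES; LiN(iPr)2, LiN(SiMe3)2 and iPrMgCl·LiCl are used as commercial solutions.

Abbreviations: TBS = tert-butyldimethylsilyl; Ar = 3,4-bis(TBSO)-5-methoxyphenyl; Sc = (2E,6R)-6-(TBSO)-3,7-dimethylocta-2,7-dien-1-yl.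

**Route**

Step 1
Reactants: 1 methyl 3,4-dihydroxy-5-methoxybenzoate
Product: 2 methyl 3,4-bis(TBSO)-5-methoxybenzoate
Conditions: TBSCl (2.5 equiv), imidazole, DMF, 23 → 40 °C
Reagents that add atoms: tert-butyldimethylsilyl chloride (TBSCl), CC(C)(C)[Si](C)(C)Cl
Why: Standard silylation of both phenols gives fluoride-labile protection that tolerates the later amide bases, PPTS and 110 °C; no stereocentre is involved.

Step 2
Reactants: 2 methyl 3,4-bis(TBSO)-5-methoxybenzoate; 3 N-methoxy-N-methylacetamide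
Product: 5 3-Ar-N-methoxy-N-methyl-3-oxopropanamide, via lithium enolate 4 (not isolated)
Conditions: 3 (2.2 equiv), LiN(iPr)2 (2.2 equiv), THF, −78 °C; then 2, −78 → −20 °C; aq. NH4Cl
Reagents that add atoms: none
Why: Crossed Claisen condensation of the amide enolate with the non-enolisable aryl ester; the second equivalent of enolate deprotonates the β-keto amide and stops over-addition.

Step 3
Reactants: 5 3-Ar-N-methoxy-N-methyl-3-oxopropanamide
Product: 6 (3S)-3-Ar-3-hydroxy-N-methoxy-N-methylpropanamide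
Conditions: RuCl[(S,S)-TsDPEN](p-cymene) (1 mol %), HCO2H/Et3N (5:2), CH2Cl2, 30 °C
Reagents that add atoms: none
Why: Noyori asymmetric transfer hydrogenation of an aryl ketone; the (S,S)-catalyst delivers hydride to the face that gives the (S)-benzylic carbinol (as with acetophenone), and this centre becomes C2 of the flavanone.

Step 4
Reactants: 7 geranyl acetate
Product: 8 (2E)-5-[(2R)-3,3-dimethyloxiran-2-yl]-3-methylpent-2-en-1-yl acetate
Conditions: Shi ketone (D-fructose-derived, 30 mol %), KHSO5 (Oxone), K2CO3, Bu4NHSO4, MeCN/CH2(OMe)2/aq. Na2B4O7 buffer, 0 °C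
Reagents that add atoms: potassium peroxymonosulfate KHSO5 (Oxone), [K+].[O-]S(=O)(=O)OO
Why: Shi asymmetric epoxidation; the chiral dioxirane attacks the electron-richer 6,7-olefin (the 2,3-olefin is deactivated by the allylic acetate) through the spiro transition state, which with the D-fructose-derived ketone gives the (R)-epoxide and so sets C6″.

Step 5
Reactants: 8 (2E)-5-[(2R)-3,3-dimethyloxiran-2-yl]-3-methylpent-2-en-1-yl acetate
Product: 9 (2E,6R)-6-hydroxy-3,7-dimethylocta-2,7-dien-1-yl acetate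
Conditions: Al(OiPr)3 (2 equiv), PhMe, 110 °C; then cold 1 M HCl
Reagents that add atoms: none
Why: Aluminium alkoxide-promoted epoxide-to-allylic alcohol isomerisation; a methyl proton is removed syn as the tertiary C–O bond breaks, so the C6–O bond and its R configuration are untouched.

Step 6
Reactants: 9 (2E,6R)-6-hydroxy-3,7-dimethylocta-2,7-dien-1-yl acetate
Product: 10 (2E,6R)-6-(TBSO)-3,7-dimethylocta-2,7-dien-1-yl acetate
Conditions: TBSCl, imidazole, DMF, 23 °C
Reagents that add atoms: tert-butyldimethylsilyl chloride (TBSCl), CC(C)(C)[Si](C)(C)Cl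
Why: Silylation of the secondary allylic alcohol keeps it from trapping the ketene in step 11; configuration is unchanged.

Step 7
Reactants: 11 2,2,6-trimethyl-4H-1,3-dioxin-4-one
Product: 12 5-iodo-2,2,6-trimethyl-4H-1,3-dioxin-4-one
Conditions: N-iodosuccinimide, AcOH, 23 °C, dark
Reagents that add atoms: N-iodosuccinimide, O=C1CCC(=O)N1I
Why: Electrophilic iodination at C5, the nucleophilic α-carbon of the vinylogous ester.

Step 8
Reactants: 12 5-iodo-2,2,6-trimethyl-4H-1,3-dioxin-4-one; 10 (2E,6R)-6-(TBSO)-3,7-dimethylocta-2,7-dien-1-yl acetate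
Product: 15 5-Sc-2,2,6-trimethyl-4H-1,3-dioxin-4-one, via dioxinonylmagnesium chloride 13 (not isolated), via dioxinonylzinc chloride 14 (not isolated)
Conditions: iPrMgCl·LiCl, THF, −40 °C; ZnCl2, −40 → 0 °C; then 10, Pd(PPh3)4 (5 mol %), THF, 23 → 45 °C
Reagents that add atoms: none
Why: Knochel iodine–magnesium exchange, transmetalation to zinc and Negishi alkenyl–allyl coupling; zerovalent palladium ionises the primary allylic acetate and C–C bond formation occurs at the unsubstituted allyl terminus with retention of the E olefin, leaving C6″ untouched.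

Step 9
Reactants: 15 5-Sc-2,2,6-trimethyl-4H-1,3-dioxin-4-one; 3 N-methoxy-N-methylacetamide
Product: 17 5-Sc-2,2-dimethyl-6-(2-oxopropyl)-4H-1,3-dioxin-4-one, via lithium dienolate 16 (not isolated)
Conditions: LiN(SiMe3)2 (2.1 equiv), THF, −78 °C; then 3 (1.1 equiv), −78 → −20 °C; aq. NH4Cl
Reagents that add atoms: none
Why: Vinylogous deprotonation of the 6-methyl group and Claisen-type C-acylation by the Weinreb amide, whose chelated tetrahedral intermediate prevents double addition.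

Step 10
Reactants: 17 5-Sc-2,2-dimethyl-6-(2-oxopropyl)-4H-1,3-dioxin-4-one; 6 (3S)-3-Ar-3-hydroxy-N-methoxy-N-methylpropanamide
Product: 20 6-[(6S)-6-Ar-6-hydroxy-2,4-dioxohexyl]-5-Sc-2,2-dimethyl-4H-1,3-dioxin-4-one, via dilithium dianion 18 (not isolated), via lithium alkoxide 19 (not isolated)
Conditions: 17, LiN(iPr)2 (2.2 equiv), THF, −78 °C; 6 (1.2 equiv), LiN(SiMe3)2 (1.0 equiv), THF, −78 °C; combine, −78 → −30 °C; aq. NH4Cl, 0 °C
Reagents that add atoms: none
Why: Acylation of a keto-dioxinone dianion at its terminal (most nucleophilic) carbon by a Weinreb amide whose hydroxyl is masked as the alkoxide; the carbinol centre is not touched.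

Step 11
Reactants: 20 6-[(6S)-6-Ar-6-hydroxy-2,4-dioxohexyl]-5-Sc-2,2-dimethyl-4H-1,3-dioxin-4-one
Product: 23 (2S)-2-Ar-5,7-dihydroxy-6-Sc-2,3-dihydro-4H-chromen-4-one, via dihydropyranone 21 (not isolated), via acylketene 22 (not isolated)
Conditions: PPTS (10 mol %), 4 Å MS, PhMe (5 mM), 60 °C, 1 h, then 110 °C, 3 h
Reagents that add atoms: none
Why: Proposed new method: PPTS first closes ring C by hemiketalisation of the δ-hydroxyl onto the distal ketone and dehydration to the vinylogous ester (the known δ-hydroxy-β-diketone → 2,3-dihydro-4H-pyran-4-one cyclodehydration, in which the C2–O bond is never broken so the S centre is retained), then above 100 °C the dioxinone loses acetone by retro-[4+2] to the α-substituted acylketene 22, whose enol is a dienylketene that can only close six-membered onto the nucleophilic pyranone α-carbon (6π electrocyclisation or intramolecular C-acylation) and tautomerises to the phloroglucinol ring with the side chain fixed at C6 and the ring oxygen fixed at C8a; the closest known reaction types are dioxinone thermolysis with late-stage aromatisation, the dienylketene closure of the Danheiser benzannulation and Claisen-type polyketide cyclisation.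

Step 12
Reactants: 23 (2S)-2-Ar-5,7-dihydroxy-6-Sc-2,3-dihydro-4H-chromen-4-one
Product: 24 (2S)-2-(3,4-dihydroxy-5-methoxyphenyl)-5,7-dihydroxy-6-[(2E,6R)-6-hydroxy-3,7-dimethylocta-2,7-dien-1-yl]-2,3-dihydro-4H-chromen-4-one
Conditions: HF·pyridine, pyridine, THF, 0 → 23 °C
Reagents that add atoms: none
Why: Buffered, non-basic fluoride cleavage of the three silyl ethers; avoiding base prevents chalcone ring-opening, which would racemise C2 and scramble the 6- and 8-substituted isomers.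

**Compound list**

1 | methyl 3,4-dihydroxy-5-methoxybenzoate | COC(=O)c1cc(O)c(O)c(OC)c1 | starting material
2 | methyl 3,4-bis(tert-butyldimethylsilyloxy)-5-methoxybenzoate | COC(=O)c1cc(O[Si](C)(C)C(C)(C)C)c(O[Si](C)(C)C(C)(C)C)c(OC)c1 | intermediate
3 | N-methoxy-N-methylacetamide | CC(=O)N(C)OC | starting material
4 | lithium 1-[methoxy(methyl)amino]ethen-1-olate (enolate of 3; not isolated) | C=C(O[Li])N(C)OC | intermediate
5 | 3-[3,4-bis(tert-butyldimethylsilyloxy)-5-methoxyphenyl]-N-methoxy-N-methyl-3-oxopropanamide | CON(C)C(=O)CC(=O)c1cc(O[Si](C)(C)C(C)(C)C)c(O[Si](C)(C)C(C)(C)C)c(OC)c1 | intermediate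
6 | (3S)-3-[3,4-bis(tert-butyldimethylsilyloxy)-5-methoxyphenyl]-3-hydroxy-N-methoxy-N-methylpropanamide | CON(C)C(=O)C[C@H](O)c1cc(O[Si](C)(C)C(C)(C)C)c(O[Si](C)(C)C(C)(C)C)c(OC)c1 | intermediate
7 | geranyl acetate, (2E)-3,7-dimethylocta-2,6-dien-1-yl acetate | CC(=O)OC/C=C(\C)CCC=C(C)C | starting material
8 | (2E)-5-[(2R)-3,3-dimethyloxiran-2-yl]-3-methylpent-2-en-1-yl acetate | CC(=O)OC/C=C(\C)CC[C@H]1OC1(C)C | intermediate
9 | (2E,6R)-6-hydroxy-3,7-dimethylocta-2,7-dien-1-yl acetate | CC(=O)OC/C=C(\C)CC[C@@H](O)C(C)=C | intermediate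
10 | (2E,6R)-6-(tert-butyldimethylsilyloxy)-3,7-dimethylocta-2,7-dien-1-yl acetate | CC(=O)OC/C=C(\C)CC[C@@H](O[Si](C)(C)C(C)(C)C)C(C)=C | intermediate
11 | 2,2,6-trimethyl-4H-1,3-dioxin-4-one | CC1=CC(=O)OC(C)(C)O1 | starting material
12 | 5-iodo-2,2,6-trimethyl-4H-1,3-dioxin-4-one | CC1=C(I)C(=O)OC(C)(C)O1 | intermediate
13 | (2,2,6-trimethyl-4-oxo-4H-1,3-dioxin-5-yl)magnesium chloride (not isolated) | CC1=C([Mg]Cl)C(=O)OC(C)(C)O1 | intermediate
14 | (2,2,6-trimethyl-4-oxo-4H-1,3-dioxin-5-yl)zinc chloride (not isolated) | CC1=C([Zn]Cl)C(=O)OC(C)(C)O1 | intermediate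
15 | 5-[(2E,6R)-6-(tert-butyldimethylsilyloxy)-3,7-dimethylocta-2,7-dien-1-yl]-2,2,6-trimethyl-4H-1,3-dioxin-4-one | C=C(C)[C@H](O[Si](C)(C)C(C)(C)C)CC/C(C)=C/CC1=C(C)OC(C)(C)OC1=O | intermediate
16 | lithium dienolate of 15, 4-lithiooxy-6-methylene form (not isolated) | C=C(C)[C@H](O[Si](C)(C)C(C)(C)C)CC/C(C)=C/CC1=C(O[Li])OC(C)(C)OC1=C | intermediate
17 | 5-[(2E,6R)-6-(tert-butyldimethylsilyloxy)-3,7-dimethylocta-2,7-dien-1-yl]-2,2-dimethyl-6-(2-oxopropyl)-4H-1,3-dioxin-4-one | C=C(C)[C@H](O[Si](C)(C)C(C)(C)C)CC/C(C)=C/CC1=C(CC(C)=O)OC(C)(C)OC1=O | intermediate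
18 | dilithium dianion of 17, bis-enolate form (not isolated) | C=C(C)[C@H](O[Si](C)(C)C(C)(C)C)CC/C(C)=C/CC1=C(O[Li])OC(C)(C)OC1=CC(O[Li])=C | intermediate
19 | lithium alkoxide of 6 (not isolated) | CON(C)C(=O)C[C@H](O[Li])c1cc(O[Si](C)(C)C(C)(C)C)c(O[Si](C)(C)C(C)(C)C)c(OC)c1 | intermediate
20 | 6-{(6S)-6-[3,4-bis(tert-butyldimethylsilyloxy)-5-methoxyphenyl]-6-hydroxy-2,4-dioxohexyl}-5-[(2E,6R)-6-(tert-butyldimethylsilyloxy)-3,7-dimethylocta-2,7-dien-1-yl]-2,2-dimethyl-4H-1,3-dioxin-4-one | C=C(C)[C@H](O[Si](C)(C)C(C)(C)C)CC/C(C)=C/CC1=C(CC(=O)CC(=O)C[C@H](O)c2cc(O[Si](C)(C)C(C)(C)C)c(O[Si](C)(C)C(C)(C)C)c(OC)c2)OC(C)(C)OC1=O | intermediate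
21 | 6-({(2S)-2-[3,4-bis(tert-butyldimethylsilyloxy)-5-methoxyphenyl]-4-oxo-3,4-dihydro-2H-pyran-6-yl}methyl)-5-[(2E,6R)-6-(tert-butyldimethylsilyloxy)-3,7-dimethylocta-2,7-dien-1-yl]-2,2-dimethyl-4H-1,3-dioxin-4-one (not isolated) | C=C(C)[C@H](O[Si](C)(C)C(C)(C)C)CC/C(C)=C/CC1=C(CC2=CC(=O)C[C@@H](c3cc(O[Si](C)(C)C(C)(C)C)c(O[Si](C)(C)C(C)(C)C)c(OC)c3)O2)OC(C)(C)OC1=O | intermediate
22 | acylketene 4-{(2S)-2-[3,4-bis(tert-butyldimethylsilyloxy)-5-methoxyphenyl]-4-oxo-3,4-dihydro-2H-pyran-6-yl}-2-[(2E,6R)-6-(tert-butyldimethylsilyloxy)-3,7-dimethylocta-2,7-dien-1-yl]-3-oxobut-1-en-1-one (not isolated) | C=C(C)[C@H](O[Si](C)(C)C(C)(C)C)CC/C(C)=C/CC(=C=O)C(=O)CC1=CC(=O)C[C@@H](c2cc(O[Si](C)(C)C(C)(C)C)c(O[Si](C)(C)C(C)(C)C)c(OC)c2)O1 | intermediate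
23 | (2S)-2-[3,4-bis(tert-butyldimethylsilyloxy)-5-methoxyphenyl]-6-[(2E,6R)-6-(tert-butyldimethylsilyloxy)-3,7-dimethylocta-2,7-dien-1-yl]-5,7-dihydroxy-2,3-dihydro-4H-chromen-4-one | C=C(C)[C@H](O[Si](C)(C)C(C)(C)C)CC/C(C)=C/Cc1c(O)cc2c(c1O)C(=O)C[C@@H](c1cc(O[Si](C)(C)C(C)(C)C)c(O[Si](C)(C)C(C)(C)C)c(OC)c1)O2 | intermediate
24 | (2S)-2-(3,4-dihydroxy-5-methoxyphenyl)-5,7-dihydroxy-6-[(2E,6R)-6-hydroxy-3,7-dimethylocta-2,7-dien-1-yl]-2,3-dihydro-4H-chromen-4-one (CNP0144204.1) | C=C(C)[C@H](O)CC/C(C)=C/Cc1c(O)cc2c(c1O)C(=O)C[C@@H](c1cc(O)c(O)c(OC)c1)O2 | target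

**Step count**

Total: 12 steps. Longest linear sequence: 8 steps (4, 5, 6, 8, 9, 10, 11, 12, from geranyl acetate).

**Steps most likely to fail and fallbacks**

Step 8 (coupling at dioxinone C5). The electron-poor alkenylzinc may transmetalate slowly, so the π-allyl complex may eliminate to dienes or lose E geometry. The fallback sets out from 10 and comes back at 23. Acetate 10 is used instead in a Tsuji–Trost allylation of commercial tert-butyl acetoacetate (Pd(PPh3)4, NaH, THF), giving the C-allylated tert-butyl β-keto ester F1. Its dianion (NaH, then nBuLi) is acetylated with 3 to the 3,5-dioxo ester F2. The trianion of F2 (LiN(iPr)2, 3.2 equiv) is acylated with alkoxide 19 to the δ-hydroxy triketo ester F3. PPTS and 4 Å MS in xylene at 60 °C close ring C to the dihydropyranone tert-butyl β-keto ester F4. At 135 °C F4 loses tert-butanol to the same acylketene 22, which closes to 23. This replaces the dioxinone by a tert-butyl ester as ketene source and the cross-coupling by soft-enolate allylation.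

Step 10 (dianion acylation with a free β-alkoxide). Retro-aldol of 19 or proton transfer may erode yield. The fallback sets out from 6 and 17 and comes back at 20. Compound 6 is silylated (Et3SiCl, imidazole) to the triethylsilyl ether Weinreb amide F5 and reduced with iBu2AlH to the β-silyloxy aldehyde F6. Aldol addition of dianion 18 to F6 gives the β-hydroxy ketone F7 (both epimers at the new carbinol). Dess–Martin oxidation gives the silyl-protected diketo-dioxinone F8. Brief HF·pyridine at 0 °C removes only the triethylsilyl group and gives 20. The C4–C4a bond is thus made by aldol addition and oxidation instead of acylation.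

Step 11 (double annulation). Water released in the first stage may hydrolyse the ketene, or the ketene may oligomerise faster than it closes onto the pyranone. The fallback sets out from 20 and comes back at 23. Compound 20 is cyclodehydrated alone (PPTS, 4 Å MS, CH2Cl2, 23 °C) and dihydropyranone 21 is isolated. Thermolysis of 21 in toluene containing methanol (110 °C) traps ketene 22 as the methyl β-keto ester F9. Ring A is then closed ionically by a titanium-mediated Dieckmann-type Claisen condensation (TiCl4, Bu3N, CH2Cl2, −78 → 0 °C) with spontaneous aromatisation to 23. The low temperature and amine base are chosen to limit epimerisation at C2.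

**Further compounds**

F1 | step 8 | tert-butyl (4E,8R)-2-acetyl-8-(tert-butyldimethylsilyloxy)-5,9-dimethyldeca-4,9-dienoate | C=C(C)[C@H](O[Si](C)(C)C(C)(C)C)CC/C(C)=C/CC(C(C)=O)C(=O)OC(C)(C)C
F2 | step 8 | tert-butyl (4E,8R)-8-(tert-butyldimethylsilyloxy)-5,9-dimethyl-2-(3-oxobutanoyl)deca-4,9-dienoate | C=C(C)[C@H](O[Si](C)(C)C(C)(C)C)CC/C(C)=C/CC(C(=O)CC(C)=O)C(=O)OC(C)(C)C
F3 | step 8 | tert-butyl (9S)-9-[3,4-bis(tert-butyldimethylsilyloxy)-5-methoxyphenyl]-2-[(2E,6R)-6-(tert-butyldimethylsilyloxy)-3,7-dimethylocta-2,7-dien-1-yl]-9-hydroxy-3,5,7-trioxononanoate | C=C(C)[C@H](O[Si](C)(C)C(C)(C)C)CC/C(C)=C/CC(C(=O)CC(=O)CC(=O)C[C@H](O)c1cc(O[Si](C)(C)C(C)(C)C)c(O[Si](C)(C)C(C)(C)C)c(OC)c1)C(=O)OC(C)(C)C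
F4 | step 8 | tert-butyl 4-{(2S)-2-[3,4-bis(tert-butyldimethylsilyloxy)-5-methoxyphenyl]-4-oxo-3,4-dihydro-2H-pyran-6-yl}-2-[(2E,6R)-6-(tert-butyldimethylsilyloxy)-3,7-dimethylocta-2,7-dien-1-yl]-3-oxobutanoate | C=C(C)[C@H](O[Si](C)(C)C(C)(C)C)CC/C(C)=C/CC(C(=O)CC1=CC(=O)C[C@@H](c2cc(O[Si](C)(C)C(C)(C)C)c(O[Si](C)(C)C(C)(C)C)c(OC)c2)O1)C(=O)OC(C)(C)C
F5 | step 10 | (3S)-3-[3,4-bis(tert-butyldimethylsilyloxy)-5-methoxyphenyl]-N-methoxy-N-methyl-3-(triethylsilyloxy)propanamide | CON(C)C(=O)C[C@H](O[Si](CC)(CC)CC)c1cc(O[Si](C)(C)C(C)(C)C)c(O[Si](C)(C)C(C)(C)C)c(OC)c1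
F6 | step 10 | (3S)-3-[3,4-bis(tert-butyldimethylsilyloxy)-5-methoxyphenyl]-3-(triethylsilyloxy)propanal | O=CC[C@H](O[Si](CC)(CC)CC)c1cc(O[Si](C)(C)C(C)(C)C)c(O[Si](C)(C)C(C)(C)C)c(OC)c1
F7 | step 10 | 6-{(6S)-6-[3,4-bis(tert-butyldimethylsilyloxy)-5-methoxyphenyl]-4-hydroxy-2-oxo-6-(triethylsilyloxy)hexyl}-5-[(2E,6R)-6-(tert-butyldimethylsilyloxy)-3,7-dimethylocta-2,7-dien-1-yl]-2,2-dimethyl-4H-1,3-dioxin-4-one | C=C(C)[C@H](O[Si](C)(C)C(C)(C)C)CC/C(C)=C/CC1=C(CC(=O)CC(O)C[C@H](O[Si](CC)(CC)CC)c2cc(O[Si](C)(C)C(C)(C)C)c(O[Si](C)(C)C(C)(C)C)c(OC)c2)OC(C)(C)OC1=O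
F8 | step 10 | 6-{(6S)-6-[3,4-bis(tert-butyldimethylsilyloxy)-5-methoxyphenyl]-2,4-dioxo-6-(triethylsilyloxy)hexyl}-5-[(2E,6R)-6-(tert-butyldimethylsilyloxy)-3,7-dimethylocta-2,7-dien-1-yl]-2,2-dimethyl-4H-1,3-dioxin-4-one | C=C(C)[C@H](O[Si](C)(C)C(C)(C)C)CC/C(C)=C/CC1=C(CC(=O)CC(=O)C[C@H](O[Si](CC)(CC)CC)c2cc(O[Si](C)(C)C(C)(C)C)c(O[Si](C)(C)C(C)(C)C)c(OC)c2)OC(C)(C)OC1=O
F9 | step 11 | methyl 4-{(2S)-2-[3,4-bis(tert-butyldimethylsilyloxy)-5-methoxyphenyl]-4-oxo-3,4-dihydro-2H-pyran-6-yl}-2-[(2E,6R)-6-(tert-butyldimethylsilyloxy)-3,7-dimethylocta-2,7-dien-1-yl]-3-oxobutanoate | C=C(C)[C@H](O[Si](C)(C)C(C)(C)C)CC/C(C)=C/CC(C(=O)CC1=CC(=O)C[C@@H](c2cc(O[Si](C)(C)C(C)(C)C)c(O[Si](C)(C)C(C)(C)C)c(OC)c2)O1)C(=O)OC
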